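**Retrosynthetic overview**

1. Oxolane numbering used throughout: O1, C2 (CH2OAr), C3 (C(OH)CH3), C4, C5 (isobutenyl). Last bond: the aryl ether C–O, by Mitsunobu coupling of diol 13 with isofraxidin 14; the CH2OH of 13 is unmasked from a CH2S(O)Tol group (Pummerer rearrangement, then reduction).
2. C5–alkenyl bond: addition of an isobutenyl trifluoroborate to the C5 oxocarbenium ion, made by oxidative decarboxylation of a C5 carboxylic acid. The carboxyl group is a traceless control element: it relays chirality to C2/C3 and is then replaced from the opposite face.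
3. Oxolane ring (the only ring formed; the coumarin is bought as 14): closed by the C2–C3 bond in a SmI2 ketyl–olefin 5-exo cyclization of the acyclic keto vinyl sulfoxide 5, which sets C2 and C3 in the same operation.
4. Enabling feature: in the oxolane the ether carbon C2 (O1–C2H) is bonded directly to the tertiary carbinol carbon C3 (C(OH)CH3). This α-alkoxy tertiary alcohol is the retron of a methyl-ketone ketyl (C3) adding to the oxygen-bearing carbon of an acceptor-substituted enol ether (O1–C2H=CH–S(O)Tol).
5. Precursor 5: oxa-Michael addition of hydroxy keto ester 3 (D-proline aldol of acetone 1 with ethyl glyoxylate 2) to ethynyl sulfoxide 4.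

Key step: step 3

Assumption: (S)-ethynyl p-tolyl sulfoxide 4 is taken as a purchasable reagent (otherwise one step from ethynylmagnesium bromide and (+)-menthyl (R)-p-toluenesulfinate); its sulfur configuration is not needed in the target and is removed in step 7.

**Route**

Step 1
Reactants: 1 acetone; 2 ethyl glyoxylate
Product: 3 ethyl (2S)-2-hydroxy-4-oxopentanoate
Conditions: D-proline (20 mol %), acetone (excess), DMSO, rt
Reagents that add atoms: none
Why: Proline-catalysed direct aldol reaction (enamine catalysis), in which the acetone enamine of D-proline should attack one face of the aldehyde through the hydrogen-bonded, carboxylic-acid-organised transition state and so set the (S)-carbinol, the mirror image of the (R)-aldols given by L-proline.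

Step 2
Reactants: 3 ethyl (2S)-2-hydroxy-4-oxopentanoate; 4 (S)-ethynyl p-tolyl sulfoxide
Product: 5 ethyl (2S)-2-({(E)-2-[(S)-4-methylbenzenesulfinyl]ethenyl}oxy)-4-oxopentanoate
Conditions: N-methylmorpholine (cat.), CH2Cl2, 0 °C to rt
Reagents that add atoms: none
Why: Amine-catalysed oxa-Michael addition of the secondary alcohol to the acceptor alkyne, which should give the (E)-β-alkoxyvinyl sulfoxide and creates no stereocentre.

Step 3
Reactants: 5 ethyl (2S)-2-({(E)-2-[(S)-4-methylbenzenesulfinyl]ethenyl}oxy)-4-oxopentanoate
Product: 6 ethyl (2S,4R,5R)-4-hydroxy-4-methyl-5-{[(S)-4-methylbenzenesulfinyl]methyl}oxolane-2-carboxylate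
Conditions: SmI2 (2.5 equiv), MeOH (5 equiv), THF, −78 to 0 °C
Reagents that add atoms: none
Why: SmI2 transfers one electron to the methyl ketone (the most easily reduced group; no HMPA, so ester and sulfoxide should survive), the trivalent samarium ketyl adds 5-exo-trig to the oxygen-bearing β-carbon of the (E)-vinyl sulfoxide, and a second electron transfer gives an α-sulfinyl organosamarium that methanol protonates before it can expel the ring oxygen. The closest known reaction type is the SmI2-induced reductive cyclization of β-alkoxyacrylates and β-alkoxyvinyl sulfoxides onto aldehydes and methyl ketones, used for 2,3-trans cyclic ethers (ketyl–olefin cyclization). The oxolane is closed in the 5-exo-trig radical mode by the bond between the ketyl carbon (C3) and the alkoxy-bearing alkene carbon (C2). C2 is controlled by the resident C5 stereocentre: in the chair-like 5-exo transition state the ester and the acceptor chain both sit pseudo-equatorial, so the sulfinylmethyl group should end cis to the ester (2,5-cis). C3 is controlled by the preference of the bulky, electron-rich O–Sm group to lie anti to the sulfinyl-bearing terminus, so the hydroxyl should end trans and the methyl cis to the C2 side chain. The step needs protonation to outrun β-elimination, secured by methanol present from the start, and the (E)-geometry of 5, secured in step 2.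

Step 4
Reactants: 6 ethyl (2S,4R,5R)-4-hydroxy-4-methyl-5-{[(S)-4-methylbenzenesulfinyl]methyl}oxolane-2-carboxylate
Product: 7 (2S,4R,5R)-4-hydroxy-4-methyl-5-{[(S)-4-methylbenzenesulfinyl]methyl}oxolane-2-carboxylic acid
Conditions: LiOH, THF/H2O, 0 °C; then 1 M HCl to pH 3
Reagents that add atoms: lithium hydroxide [Li+].[OH-]
Why: Ester saponification, which leaves the sulfoxide and the tertiary alcohol untouched and makes any epimerization at C5 irrelevant because that centre is erased in step 5.

Step 5
Reactants: 7 (2S,4R,5R)-4-hydroxy-4-methyl-5-{[(S)-4-methylbenzenesulfinyl]methyl}oxolane-2-carboxylic acid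
Product: 8 (4R,5R)-4-hydroxy-4-methyl-5-{[(S)-4-methylbenzenesulfinyl]methyl}oxolan-2-yl acetate (both C2 epimers)
Conditions: Pb(OAc)4, pyridine (cat.), THF, rt
Reagents that add atoms: lead tetraacetate CC(=O)O[Pb](OC(C)=O)(OC(C)=O)OC(C)=O
Why: Oxidative decarboxylation of an α-alkoxy acid by tetravalent lead (loss of CO2, oxidation of the α-oxy radical to the C5 oxocarbenium ion, capture by acetate), which deliberately erases the C5 stereocentre after it has done its work in step 3.

Step 6
Reactants: 8 (4R,5R)-4-hydroxy-4-methyl-5-{[(S)-4-methylbenzenesulfinyl]methyl}oxolan-2-yl acetate; 9 potassium trifluoro(2-methylprop-1-en-1-yl)borate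
Product: 10 (2R,3R,5R)-3-methyl-2-{[(S)-4-methylbenzenesulfinyl]methyl}-5-(2-methylprop-1-en-1-yl)oxolan-3-ol
Conditions: BF3·OEt2, CH2Cl2/MeCN, −40 °C
Reagents that add atoms: none
Why: Lewis-acid-mediated addition of an alkenyltrifluoroborate to a cyclic oxocarbenium ion (C-glycosylation type), in which inside attack on the envelope with the C3 oxygen pseudoaxial should bring the nucleophile in anti to the C3 methyl and the C2 sulfinylmethyl group, setting C5 with the isobutenyl group cis to the C3 hydroxyl and trans to the C2 side chain.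

Step 7
Reactants: 10 (2R,3R,5R)-3-methyl-2-{[(S)-4-methylbenzenesulfinyl]methyl}-5-(2-methylprop-1-en-1-yl)oxolan-3-ol
Product: 13 (2S,3R,5R)-2-(hydroxymethyl)-3-methyl-5-(2-methylprop-1-en-1-yl)oxolan-3-ol, via trifluoroacetoxy sulfide 11 (not isolated), via aldehyde 12 (not isolated)
Conditions: (CF3CO)2O, 2,4,6-collidine, MeCN, 0 °C; aq NaHCO3; then NaBH4, EtOH, 0 °C
Reagents that add atoms: trifluoroacetic anhydride O=C(OC(=O)C(F)(F)F)C(F)(F)F
Why: Pummerer rearrangement of the sulfoxide to the α-acyloxy sulfide, hydrolysis to the aldehyde and immediate borohydride reduction, so that the epimerizable C2 aldehyde is consumed as it forms, any tertiary trifluoroacetate is cleaved in the basic stage and no stereocentre is created.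

Step 8
Reactants: 13 (2S,3R,5R)-2-(hydroxymethyl)-3-methyl-5-(2-methylprop-1-en-1-yl)oxolan-3-ol; 14 isofraxidin
Product: 15 7-{[(2S,3R,5R)-3-hydroxy-3-methyl-5-(2-methylprop-1-en-1-yl)oxolan-2-yl]methoxy}-6,8-dimethoxy-2H-chromen-2-one
Conditions: PPh3, DIAD, THF, 0 °C to rt
Reagents that add atoms: none
Why: Mitsunobu etherification of the primary alcohol with the acidic phenol, which should leave the tertiary alcohol, the allylic ether and all three stereocentres untouched.

**Compound list**

1 | acetone | CC(C)=O | starting material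
2 | ethyl glyoxylate | CCOC(=O)C=O | starting material
3 | ethyl (2S)-2-hydroxy-4-oxopentanoate | CC(=O)C[C@H](O)C(=O)OCC | intermediate
4 | (S)-ethynyl p-tolyl sulfoxide (1-[(S)-ethynesulfinyl]-4-methylbenzene) | Cc1ccc(cc1)[S@@](=O)C#C | starting material
5 | ethyl (2S)-2-({(E)-2-[(S)-4-methylbenzenesulfinyl]ethenyl}oxy)-4-oxopentanoate | Cc1ccc(cc1)[S@@](=O)/C=C/O[C@@H](CC(C)=O)C(=O)OCC | intermediate
6 | ethyl (2S,4R,5R)-4-hydroxy-4-methyl-5-{[(S)-4-methylbenzenesulfinyl]methyl}oxolane-2-carboxylate | Cc1ccc(cc1)[S@@](=O)C[C@@H]1O[C@H](C(=O)OCC)C[C@@]1(C)O | intermediate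
7 | (2S,4R,5R)-4-hydroxy-4-methyl-5-{[(S)-4-methylbenzenesulfinyl]methyl}oxolane-2-carboxylic acid | Cc1ccc(cc1)[S@@](=O)C[C@@H]1O[C@H](C(=O)O)C[C@@]1(C)O | intermediate
8 | (4R,5R)-4-hydroxy-4-methyl-5-{[(S)-4-methylbenzenesulfinyl]methyl}oxolan-2-yl acetate (both C2 epimers) | Cc1ccc(cc1)[S@@](=O)C[C@@H]1OC(OC(C)=O)C[C@@]1(C)O | intermediate
9 | potassium trifluoro(2-methylprop-1-en-1-yl)borate | CC(C)=C[B-](F)(F)F.[K+] | starting material
10 | (2R,3R,5R)-3-methyl-2-{[(S)-4-methylbenzenesulfinyl]methyl}-5-(2-methylprop-1-en-1-yl)oxolan-3-ol | Cc1ccc(cc1)[S@@](=O)C[C@@H]1O[C@@H](C=C(C)C)C[C@@]1(C)O | intermediate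
11 | [(2R,3R,5R)-3-hydroxy-3-methyl-5-(2-methylprop-1-en-1-yl)oxolan-2-yl][(4-methylphenyl)sulfanyl]methyl trifluoroacetate | Cc1ccc(cc1)SC(OC(=O)C(F)(F)F)[C@@H]1O[C@@H](C=C(C)C)C[C@@]1(C)O | intermediate
12 | (2R,3R,5R)-3-hydroxy-3-methyl-5-(2-methylprop-1-en-1-yl)oxolane-2-carbaldehyde | O=C[C@@H]1O[C@@H](C=C(C)C)C[C@@]1(C)O | intermediate
13 | (2S,3R,5R)-2-(hydroxymethyl)-3-methyl-5-(2-methylprop-1-en-1-yl)oxolan-3-ol | OC[C@@H]1O[C@@H](C=C(C)C)C[C@@]1(C)O | intermediate
14 | isofraxidin (7-hydroxy-6,8-dimethoxy-2H-chromen-2-one) | COc1cc2ccc(=O)oc2c(OC)c1O | starting material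
15 | 7-{[(2S,3R,5R)-3-hydroxy-3-methyl-5-(2-methylprop-1-en-1-yl)oxolan-2-yl]methoxy}-6,8-dimethoxy-2H-chromen-2-one | COc1cc2ccc(=O)oc2c(OC)c1OC[C@@H]1O[C@@H](C=C(C)C)C[C@@]1(C)O | target

**Step count and risks**

Total step count: 8. Longest linear sequence: 8 steps (1 to 15).

Steps most likely to fail:

Step 3. Samarium could chelate between the ketyl oxygen and the C5 ester and reverse the facial selectivity. Over-reduction (C–O cleavage next to the ester, deoxygenation of the sulfoxide) or β-elimination of the α-sulfinyl organosamarium could reopen the ring. The fallback sets out from 2 and comes back at 6. It forms the same C2–C3 bond by a vinyl-radical 5-exo cyclization and installs the tertiary alcohol afterwards. Barbier 2-bromoallylation of 2 with 2,3-dibromopropene and indium powder, followed by kinetic resolution with a lipase, should give ethyl (2S)-4-bromo-2-hydroxypent-4-enoate F1. Oxa-Michael addition of F1 to 4 (N-methylmorpholine) gives ethyl (2S)-4-bromo-2-({(E)-2-[(S)-4-methylbenzenesulfinyl]ethenyl}oxy)pent-4-enoate F2. Bu3SnH with Et3B generates the vinyl radical, which should close 5-exo onto the β-alkoxyvinyl sulfoxide to the 2,5-cis compound ethyl (2S,5R)-4-methylidene-5-{[(S)-4-methylbenzenesulfinyl]methyl}oxolane-2-carboxylate F3. Mukaiyama hydration (Mn(dpm)3, PhSiH3, O2, then PPh3) should deliver oxygen to the face opposite both ring substituents and give 6.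

Step 6. The nucleophile could attack both faces of the oxocarbenium ion, or the Lewis acid could ionize the allylic C5–O bond of 10 once it has formed. The fallback sets out from 7 and comes back at 10. It replaces the cationic two-step sequence by a radical cross-coupling: decarboxylative alkenylation of 7 with 1-bromo-2-methylprop-1-ene under dual photoredox and nickel catalysis (Ir[dF(CF3)ppy]2(dtbbpy)PF6, NiCl2·glyme, 4,4'-di-tert-butyl-2,2'-bipyridine, Cs2CO3, DMSO, blue light). The C5 radical is expected to be captured by nickel on the face opposite the C3 methyl and the C2 side chain, and no Lewis acid touches the product. It makes no compound outside the list (F0).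

Step 7. The α-alkoxy aldehyde could epimerize at C2 before it is reduced, or the thionium ion and the acid set free could attack the alkene or ionize the allylic ether. The fallback sets out from 6 and comes back at 13. It removes the sulfur before the alkene exists. Pummerer rearrangement and borohydride reduction of 6 give a primary alcohol that should lactonize onto the cis ester to (1S,5S,6R)-6-hydroxy-6-methyl-3,8-dioxabicyclo[3.2.1]octan-2-one F4. LiOH opens it to (2S,4R,5S)-4-hydroxy-5-(hydroxymethyl)-4-methyloxolane-2-carboxylic acid F5. Decarboxylation with Pb(OAc)4 then traps the C5 cation with the primary hydroxyl as the internal acetal (1S,4S,5R)-5-methyl-2,7-dioxabicyclo[2.2.1]heptan-5-ol F6. BF3·OEt2 and 9 should open the acetal at the less hindered primary oxygen and deliver the isobutenyl group to C5 anti to the departing bridge, giving 13.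

**Further compounds**

F1 | step 3 | ethyl (2S)-4-bromo-2-hydroxypent-4-enoate | C=C(Br)C[C@H](O)C(=O)OCC
F2 | step 3 | ethyl (2S)-4-bromo-2-({(E)-2-[(S)-4-methylbenzenesulfinyl]ethenyl}oxy)pent-4-enoate | Cc1ccc(cc1)[S@@](=O)/C=C/O[C@@H](CC(Br)=C)C(=O)OCC
F3 | step 3 | ethyl (2S,5R)-4-methylidene-5-{[(S)-4-methylbenzenesulfinyl]methyl}oxolane-2-carboxylate | Cc1ccc(cc1)[S@@](=O)C[C@@H]1O[C@H](C(=O)OCC)CC1=C
F0 | step 6 | none | none
F4 | step 7 | (1S,5S,6R)-6-hydroxy-6-methyl-3,8-dioxabicyclo[3.2.1]octan-2-one | O=C1OC[C@@H]2O[C@H]1C[C@@]2(C)O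
F5 | step 7 | (2S,4R,5S)-4-hydroxy-5-(hydroxymethyl)-4-methyloxolane-2-carboxylic acid | OC[C@@H]1O[C@H](C(=O)O)C[C@@]1(C)O
F6 | step 7 | (1S,4S,5R)-5-methyl-2,7-dioxabicyclo[2.2.1]heptan-5-ol | C2[C@@H]1O[C@H](O2)C[C@@]1(C)O
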